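## Structural features

The target is 5,7,8-trimethoxy-2-(2,3,4,5-tetramethoxyphenyl)-4H-chromen-4-one, a fully O-methylated flavone of formula C22H24O9. Ring C is a 4-pyranone (O1, C2, C3, C4, C4a, C8a) fused through the C4a–C8a bond to the benzene ring A, and C2 carries ring B through a single aryl–vinyl bond. Ring A bears methoxy groups at C5, C7 and C8 and one hydrogen at C6. Ring B bears four adjacent methoxy groups at C2' to C5' and one hydrogen at C6'. There is no stereocentre and no stereogenic double bond, so no question of relative or absolute configuration arises.

The sensitive sites are three. The vinylogous ester of ring C can be opened at C2 by hard nucleophiles and strong aqueous base. The methyl ethers next to the carbonyl system (C5, C2') are the ones Lewis acids cleave first. The two electron-rich arenes and C3 are open to electrophiles and oxidants.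

The real difficulty is regiochemical. Ring A must carry the 5,7,8 pattern and not the isomeric 5,6,7 pattern, and classical phenol chemistry distinguishes C8 from C6 poorly. Ring B must carry four contiguous oxygens.

The key step uses two facts. C5–C6–C7–C8 is a four-carbon chain oxygenated at C5, C7 and C8, which is the pattern of a 1,1,3,4-tetraoxygenated butadiene. C4a=C8a is the enone double bond of a monocyclic 4-pyranone. Ring A can therefore be built onto a finished ring C by [4+2] cycloaddition and aromatisation.

## Logic of the disconnections

**19 to 18.** The O–CH3 bond at C5 is cut. The ring-forming step delivers the C5 oxygen as a silyl ether, hence as a free phenol, because the ketene acetal carbon keeps its silyloxy group when the ketal collapses. Nothing is gained in skeleton, but the cut allows the easily made mixed methyl silyl ketene acetal to be used. The forward step must alkylate a phenol that is hydrogen-bonded to the C4 carbonyl. This calls for excess reagent and heat, and no other nucleophilic site competes, since every other oxygen is already an ether.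

**18 to 10 and 15 (through 17 and 16).** The bonds C4a–C5 and C8–C8a are cut. The three oxygens of ring A then come from an acyclic four-carbon unit, and their positions are decided by the polarity of the two partners and not by substitution chemistry on an arene. Rings B and C are left untouched. The forward step demands that 10 reacts as a dienophile only at its brominated double bond, in the orientation that joins the methoxy-bearing terminus of 15 to the unsubstituted carbon next to the ring oxygen. The adduct must also lose hydrogen bromide and methanol cleanly.

**10 to 9.** The O1–C6 bond of the pyranone is cut. An enol oxygen adding to a β-methoxy enone with loss of methanol is a simple acid-catalysed condensation. Ring C is reduced to an open-chain 1,3-dione. The acid must not cleave aryl methyl ethers, and the bromine must remain on the enone carbon.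

**9 to 3 and 7 (through 8).** The bond between the aroyl carbonyl carbon and the methylene carbon is cut. This is a C-acylation of a methyl ketone enolate. It divides the molecule into ring B as the acyl electrophile and a four-carbon enone that already carries the bromine on the right carbon. The forward step needs kinetic deprotonation at the methyl group, C-acylation in preference to O-acylation, and a second equivalent of enolate to take up the acidic proton of the product.

**3 to 1 (through 2).** The C–Br bond is cut. In 1 only one carbon is nucleophilic, so the position of the halogen is unambiguous. On the finished aryl pyranone an electrophilic halogen would have to choose between C5 and C3 of ring C and C6' of ring B. The addition–elimination must stop at the monobromide.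

**7 to 6 to 4 (through 5).** The C–Cl bond and then the aryl–carboxyl bond are cut. The two ring hydrogens of 4 are equivalent and each is ortho to a methoxy group, so directed metalation gives one aryl anion. The forward steps need dry conditions and a carboxylation that avoids addition of a second aryl anion.

**15 to 13 to 11 (through 14 and 12).** The O–Si bond and then the enol ether O–CH3 bond are cut. The diene is reduced to a commercial β-keto ester that already holds all four carbons and the future C8 oxygen. The forward steps need deprotonation at the γ-carbon and not the α-carbon, silylation at oxygen and not carbon, and exclusion of moisture.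

## Other disconnections considered

**Alternative 1:** The cut is C4a–C8a, with ring A folded from a linear polyketide. In the forward key step, methyl (E)-9-(2,3,4,5-tetramethoxyphenyl)-3,5,7-trioxonon-8-enoate A1, held as its chelate with Mg(OMe)2, would undergo Claisen condensation of the C6 methylene onto the ester carbon. This would give (E)-2',4',6'-trihydroxy-2,3,4,5-tetramethoxychalcone A2.
- In its favour: the reaction type is established in biomimetic polyketide chemistry, so on mechanistic precedent it is better than step 8. The new ring of A2 is a symmetric phloroglucinol, so the ring-forming step raises no question of orientation, a point on which it is at least the equal of the chosen plan. No halogen or silicon is carried.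
- Against it: A1 is a triketo ester with an enone, and it can close in several ways. Aldol closure of C2 onto the C7 carbonyl, lactonisation to pyranones and conjugate addition of internal enolates to the cinnamoyl unit all compete with the Claisen mode. A1 also needs several enolate acylations to make.
- The decisive structural weakness is that A2 has no oxygen at the future C8. After oxidative closure to 5,7-dihydroxy-2-(2,3,4,5-tetramethoxyphenyl)chromen-4-one A3, a hydroxyl must be introduced at C8 in competition with C6, and three phenols must be methylated.
- Step economy: at least four operations follow the key step, against one in the chosen plan, which installs all three oxygens of ring A at once.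

**Alternative 2:** The cut removes C3 as a one-carbon unit by cutting C2–C3 and C3–C4. In the forward key step, 4,6,7-trimethoxy-2-(2,3,4,5-tetramethoxyphenyl)benzofuran-3(2H)-one A4 would be silylated to 4,6,7-trimethoxy-2-(2,3,4,5-tetramethoxyphenyl)-3-(trimethylsilyloxy)benzofuran A5. A dihalocarbene from CHCl3 and KOt-Bu would add to the C2=C3 bond of A5, and opening of the cyclopropane with loss of chloride and silyl would give 3-chloro-5,7,8-trimethoxy-2-(2,3,4,5-tetramethoxyphenyl)chromen-4-one A6.
- In its favour: all seven methoxy groups are fixed in A4, so the key step makes no regiochemical decision about ring A. On this point it is better than the chosen plan, which relies on the orientation of a cycloaddition. Carbene ring expansion of cyclic silyl enol ethers to α-chloro enones is a known reaction type, so its precedent is somewhat closer than that of step 8. A6 is one step from the target, the same count as in the chosen plan.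
- Against it: the 5,7,8 pattern has to be built beforehand by classical acylation chemistry on a tetraoxygenated benzene, which is the very problem the chosen key step removes. A4 is a 2-aryl coumaranone prone to autoxidation at C2. The C2=C3 bond of A5 is tetrasubstituted and part of a furan. The final hydrodechlorination (H2, palladium on carbon) must spare the C2=C3 bond of ring C.
- Step economy: roughly equal overall, with about five steps to A4, then silylation, ring expansion and dechlorination. A chlorine is introduced only to be removed.

**Alternative 3:** The cuts are O1–C8a and C4–C4a, and then O1–C2. In the forward key step, 3,5-dimethoxy-2-(trimethylsilyl)phenyl trifluoromethanesulfonate A7 with CsF would release 3,5-dimethoxybenzyne A8. A8 would insert into the carboxyl C–O bond of 3-(2,3,4,5-tetramethoxyphenyl)propiolic acid A9, and the phenoxide would close ring C by conjugate addition to the ynone. This would give 5,7-dimethoxy-2-(2,3,4,5-tetramethoxyphenyl)chromen-4-one A10.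
- In its favour: insertion of arynes into carboxylic acid C–O bonds with closure onto an ynone is a known route to chromones, so in precedent it is better than step 8. It is as convergent as the chosen plan and forms ring C and the A–B link in one flask. Attack of the carboxylate at the aryne carbon remote from the flanking methoxy group gives the 5,7 pattern correctly.
- Against it: A10 has no oxygen at C8. Late introduction (halogenation, then copper-catalysed methoxylation) would have to select C8 over C6, C3 and C6' of the electron-rich ring B. An aryne that already carries the C8 oxygen would be flanked by oxygen on both sides and would lose its regiocontrol. Competing O–H insertion to an aryl ester and decarboxylation of A9 are further risks.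
- Step economy: about three steps to A7, two to three to A9, the key step and two to three steps for C8, which is longer than the chosen plan. The chosen plan is weaker in precedent but better in structure, because its key step sets the complete oxygenation of ring A.

Key step: step 8

Remark on the chemistry: the double-bond geometry of 15 and the relative configurations of 2 and 16 do not affect the outcome, since all of these elements are lost before 18 is reached; 2 and 16 are therefore listed as mixtures of stereoisomers. Bromine is placed on the four-carbon enone before ring B is attached, a change in the preparation of 10 that leaves its structure and the key disconnection untouched.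

## Steps

Step 1
Reactants: 1 (E)-4-methoxybut-3-en-2-one
Product: 3 (Z)-3-bromo-4-methoxybut-3-en-2-one, via 3,4-dibromo-4-methoxybutan-2-one 2 (not isolated)
Conditions: Br2 (1.0 equiv), CH2Cl2, −78 °C; then Et3N (1.2 equiv), −78 °C to rt
Reagents that add atoms: bromine, BrBr
Why: Electrophilic addition of bromine to the enol ether double bond, then amine-induced loss of HBr (the proton α to the carbonyl and the bromide of the α-bromo ether), is the standard α-halogenation of a vinylogous ester; C3 is the only nucleophilic carbon of 1, so the halogen can end up nowhere else.

Step 2
Reactants: 4 1,2,3,4-tetramethoxybenzene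
Product: 6 2,3,4,5-tetramethoxybenzoic acid, via 2,3,4,5-tetramethoxyphenyllithium 5 (not isolated)
Conditions: n-BuLi (1.1 equiv), TMEDA (1.1 equiv), THF, 0 °C; then CO2, −78 °C to rt; then 1 M HCl
Reagents that add atoms: carbon dioxide, O=C=O
Why: Directed ortho-metalation followed by carboxylation; the two ring hydrogens of 4 are equivalent and each lies ortho to a methoxy group, so a single aryllithium should form.

Step 3
Reactants: 6 2,3,4,5-tetramethoxybenzoic acid
Product: 7 2,3,4,5-tetramethoxybenzoyl chloride
Conditions: (COCl)2 (1.3 equiv), DMF (cat.), CH2Cl2, 0 °C to rt; evaporation, used crude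
Reagents that add atoms: oxalyl chloride, O=C(Cl)C(=O)Cl
Why: Acid chloride formation under chloroiminium catalysis; the conditions are free of Lewis acid and should leave the four aryl methyl ethers intact.

Step 4
Reactants: 3 (Z)-3-bromo-4-methoxybut-3-en-2-one; 7 2,3,4,5-tetramethoxybenzoyl chloride
Product: 9 (Z)-4-bromo-5-methoxy-1-(2,3,4,5-tetramethoxyphenyl)pent-4-ene-1,3-dione, via lithium enolate 8 (not isolated)
Conditions: 3 (2.0 equiv), LiN(SiMe3)2 (2.1 equiv), THF, −78 °C; then 7 (1.0 equiv), −78 to −40 °C; aq. NH4Cl
Reagents that add atoms: none
Why: Claisen-type C-acylation of a kinetic lithium methyl-ketone enolate by an aroyl chloride, the established entry to 5-methoxypent-4-ene-1,3-diones; the second equivalent of enolate takes up the proton of the more acidic product, and the vinylic bromide should be inert to the hindered amide base at low temperature.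

Step 5
Reactants: 9 (Z)-4-bromo-5-methoxy-1-(2,3,4,5-tetramethoxyphenyl)pent-4-ene-1,3-dione
Product: 10 5-bromo-2-(2,3,4,5-tetramethoxyphenyl)-4H-pyran-4-one
Conditions: CF3CO2H (5 equiv), CH2Cl2, 0 °C to rt
Reagents that add atoms: none
Why: Acid-catalysed 6-endo-trig addition of the aryl-ketone enol oxygen to the β-methoxy enone and loss of methanol (addition–elimination) closes the 4-pyranone, the known cyclisation of such diones; the bromine lies on the carbon that becomes C5 by construction.

Step 6
Reactants: 11 methyl 4-methoxy-3-oxobutanoate
Product: 13 methyl (E)-3,4-dimethoxybut-2-enoate, via methyl 3,3,4-trimethoxybutanoate 12 (not isolated)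
Conditions: HC(OMe)3 (1.5 equiv), H2SO4 (cat.), rt; then distillation from the acid
Reagents that add atoms: trimethyl orthoformate, COC(OC)OC
Why: Acid-catalysed ketalisation by the orthoformate and thermal loss of methanol should give the conjugated β-methoxy enoate, as in the standard preparation of β-alkoxycrotonates; the E isomer, with the methoxymethyl group syn to the ester, is the thermodynamic one.

Step 7
Reactants: 13 methyl (E)-3,4-dimethoxybut-2-enoate
Product: 15 (1Z,3Z)-1,3,4-trimethoxy-1-(trimethylsilyloxy)buta-1,3-diene, via lithium dienolate 14 (not isolated)
Conditions: LiN(i-Pr)2 (1.1 equiv), THF, −78 °C; then Me3SiCl (1.2 equiv), −78 °C to rt; pentane, filtration, distillation under reduced pressure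
Reagents that add atoms: chlorotrimethylsilane, C[Si](C)(C)Cl
Why: Vinylogous (γ) deprotonation of a β-alkoxy enoate and O-silylation of the dienolate is the standard route to 1,3-dialkoxy-1-silyloxybutadienes; the methoxymethyl group syn to the ester is deprotonated by the ester-bound amide, and the hard silyl chloride should react at oxygen.

Step 8
Reactants: 10 5-bromo-2-(2,3,4,5-tetramethoxyphenyl)-4H-pyran-4-one; 15 (1Z,3Z)-1,3,4-trimethoxy-1-(trimethylsilyloxy)buta-1,3-diene
Product: 18 5-hydroxy-7,8-dimethoxy-2-(2,3,4,5-tetramethoxyphenyl)-4H-chromen-4-one, via cycloadduct 16 (not isolated), via silyl ether 17 (not isolated)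
Conditions: 15 (3 equiv), 2,6-lutidine (1.5 equiv), toluene, 100 °C, sealed tube; then 1 M HCl, THF, rt
Reagents that add atoms: none
Why: Proposed new method: a normal-electron-demand, strongly asynchronous [4+2] cycloaddition in which C4 of 15, the terminus made nucleophilic by the three oxygens at C1 and C3, bonds to the oxygen-bearing β-carbon C6 of the bromoenone in 10 (future C8a) ahead of the bond from the ketene acetal carbon C1 to the bromine-bearing C5 (future C4a), the stepwise limit being a vinylogous Mukaiyama–Michael addition followed by closure of the bromo enolate on the dialkoxycarbenium ion; the closest known reaction types are the regioselective benzannulation of 2-halo-1,4-quinones with 1,3-dialkoxy-1-silyloxybutadienes and the cycloaddition of siloxydienes to chromones that carry an acceptor at C3, from which this case differs in that bromine and the cross-conjugated carbonyl are the only activation. Ring A, the only ring formed, closes by suprafacial union of the diene termini with C5=C6 of 10, which in the stepwise limit is a 6-(enolexo)-exo-trig closure of C4a onto C5. The stereocentres of 16 (C4a, C5, C8, C8a) are transient and none survives, so no stereocontrol is required. Aromatisation needs no anti-periplanar H/Br pair: the C5 ketal ionises with loss of methanol and of H8, the C4a–Br bond then becomes a doubly vinylogous α-bromo ether (Br–C4a–C5=C6–C7=C8–OMe) that ionises readily, and loss of H8a to the lutidine should give 17, which aqueous acid desilylates to 18. The step needs orientational selectivity and site selectivity between C5=C6 and C2=C3 of 10; the first follows from the polarity match of the most nucleophilic diene terminus with the unsubstituted β-carbon, the second from the bromine, which lowers the LUMO at its own double bond and is the only leaving group, and from the aryl group, which shields and deactivates C2=C3.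

Step 9
Reactants: 18 5-hydroxy-7,8-dimethoxy-2-(2,3,4,5-tetramethoxyphenyl)-4H-chromen-4-one
Product: 19 5,7,8-trimethoxy-2-(2,3,4,5-tetramethoxyphenyl)-4H-chromen-4-one
Conditions: Me2SO4 (3 equiv), K2CO3 (5 equiv), acetone, reflux
Reagents that add atoms: dimethyl sulfate, COS(=O)(=O)OC
Why: Williamson O-methylation of a phenol; the C5 hydroxyl is the only acidic site, and its hydrogen bond to the C4 carbonyl only slows the reaction, which excess reagent and reflux should overcome.

## Compound list

1 | (E)-4-methoxybut-3-en-2-one | CO/C=C/C(C)=O | starting material
2 | 3,4-dibromo-4-methoxybutan-2-one (mixture of diastereomers) | COC(Br)C(Br)C(C)=O | intermediate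
3 | (Z)-3-bromo-4-methoxybut-3-en-2-one | CO/C=C(\Br)C(C)=O | intermediate
4 | 1,2,3,4-tetramethoxybenzene | COc1ccc(OC)c(OC)c1OC | starting material
5 | 2,3,4,5-tetramethoxyphenyllithium | [Li]c1cc(OC)c(OC)c(OC)c1OC | intermediate
6 | 2,3,4,5-tetramethoxybenzoic acid | COc1cc(C(=O)O)c(OC)c(OC)c1OC | intermediate
7 | 2,3,4,5-tetramethoxybenzoyl chloride | COc1cc(C(=O)Cl)c(OC)c(OC)c1OC | intermediate
8 | lithium (Z)-3-bromo-4-methoxybuta-1,3-dien-2-olate | CO/C=C(\Br)C(=C)O[Li] | intermediate
9 | (Z)-4-bromo-5-methoxy-1-(2,3,4,5-tetramethoxyphenyl)pent-4-ene-1,3-dione | CO/C=C(\Br)C(=O)CC(=O)c1cc(OC)c(OC)c(OC)c1OC | intermediate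
10 | 5-bromo-2-(2,3,4,5-tetramethoxyphenyl)-4H-pyran-4-one | O=c1cc(-c2cc(OC)c(OC)c(OC)c2OC)occ1Br | intermediate
11 | methyl 4-methoxy-3-oxobutanoate (methyl 4-methoxyacetoacetate) | COCC(=O)CC(=O)OC | starting material
12 | methyl 3,3,4-trimethoxybutanoate | COCC(OC)(OC)CC(=O)OC | intermediate
13 | methyl (E)-3,4-dimethoxybut-2-enoate | COC/C(OC)=C\C(=O)OC | intermediate
14 | lithium (1E,3Z)-1,3,4-trimethoxybuta-1,3-dien-1-olate (O–Li syn to C3) | CO/C=C(OC)/C=C(/OC)O[Li] | intermediate
15 | (1Z,3Z)-1,3,4-trimethoxy-1-(trimethylsilyloxy)buta-1,3-diene | CO/C=C(OC)/C=C(/OC)O[Si](C)(C)C | intermediate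
16 | 4a-bromo-5,7,8-trimethoxy-2-(2,3,4,5-tetramethoxyphenyl)-5-(trimethylsilyloxy)-4a,5,8,8a-tetrahydro-4H-chromen-4-one (racemic mixture of diastereomers) | O=C1C=C(c2cc(OC)c(OC)c(OC)c2OC)OC2C(OC)C(OC)=CC(OC)(O[Si](C)(C)C)C12Br | intermediate
17 | 7,8-dimethoxy-2-(2,3,4,5-tetramethoxyphenyl)-5-(trimethylsilyloxy)-4H-chromen-4-one | COc1cc(O[Si](C)(C)C)c2c(=O)cc(-c3cc(OC)c(OC)c(OC)c3OC)oc2c1OC | intermediate
18 | 5-hydroxy-7,8-dimethoxy-2-(2,3,4,5-tetramethoxyphenyl)-4H-chromen-4-one | COc1cc(O)c2c(=O)cc(-c3cc(OC)c(OC)c(OC)c3OC)oc2c1OC | intermediate
19 | 5,7,8-trimethoxy-2-(2,3,4,5-tetramethoxyphenyl)-4H-chromen-4-one | COc1cc(-c2cc(=O)c3c(OC)cc(OC)c(OC)c3o2)c(OC)c(OC)c1OC | target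

## Step count and least certain steps

Total step count: 9. Longest linear sequence: 6 steps (4 to 6 to 7 to 9 to 10 to 18 to 19; steps 2, 3, 4, 5, 8 and 9).

**Step 8 (key step, the only step without direct precedent).**
- What may go wrong: the dienophilic reactivity of the bromopyranone may be too low, so that thermal decay and protodesilylation of the diene outrun the cycloaddition. After the first bond has formed, β-elimination of the ring oxygen with opening of ring C may compete with closure of ring A. The cis-fused bromo ketone may also lose hydrogen bromide slowly. Loss of silanol instead of methanol from the ketal would be harmless, since it leads to 19 itself and the crude mixture converges in step 9.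
- Fallback by known chemistry, from 7 to 19: the commercial 1-(2-hydroxy-3,4,6-trimethoxyphenyl)ethanone F1 would be acylated with 7 in pyridine to give 2-acetyl-3,5,6-trimethoxyphenyl 2,3,4,5-tetramethoxybenzoate F2. Baker–Venkataraman rearrangement (KOH, pyridine, 50 °C) would give 1-(2-hydroxy-3,4,6-trimethoxyphenyl)-3-(2,3,4,5-tetramethoxyphenyl)propane-1,3-dione F3. Cyclodehydration (H2SO4 cat., AcOH, 100 °C) would then give 19 directly, bypassing 10, 15 and 18. The oxygenation of ring A is then bought with F1 and no longer created in the route.

**Step 4.**
- What may go wrong: O-acylation and proton transfer from the product dione may erode the C-acylation, and the bromo enolate may decay before it is acylated.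
- Fallback, from 1 and 7 to 10: the lithium enolate of 1 (LiN(SiMe3)2, THF, −78 °C) would be acylated with 7 to give (E)-5-methoxy-1-(2,3,4,5-tetramethoxyphenyl)pent-4-ene-1,3-dione F4. Cyclisation with CF3CO2H would give 2-(2,3,4,5-tetramethoxyphenyl)-4H-pyran-4-one F5. Bromination of F5 with pyridinium tribromide in CH2Cl2 would return to the route at 10. Step 1 is then not needed. The price is that the halogen must select C5 over C3 and over C6' of ring B, which is why this order is held in reserve.

**Step 7.**
- What may go wrong: α-deprotonation with self-condensation of the ester, silylation at carbon, and hydrolytic loss of the silyl ketene acetal during isolation. An isomer with the terminal methoxy group turned inward would also react sluggishly in step 8.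
- Fallback, from 11 to 19: 11 would be silylated (Me3SiCl, Et3N) to methyl 4-methoxy-3-(trimethylsilyloxy)but-2-enoate F6. Deprotonation and silylation (LiN(i-Pr)2, Me3SiCl, THF, −78 °C) would give 1,4-dimethoxy-1,3-bis(trimethylsilyloxy)buta-1,3-diene F7, a diene class made routinely from β-keto esters. Cycloaddition of F7 with 10 under the conditions of step 8 should give 5,7-dihydroxy-8-methoxy-2-(2,3,4,5-tetramethoxyphenyl)-4H-chromen-4-one F8. Methylation of both hydroxyls of F8 with Me2SO4 and K2CO3 would return to the route at 19.

**Step 2.**
- What may go wrong: incomplete metalation, nucleophilic demethylation of a methoxy group by the alkyllithium, and addition of the aryllithium to the lithium carboxylate to give a diaryl ketone.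
- Fallback, from 4 to 6: Vilsmeier–Haack formylation of 4 (POCl3, DMF) would give 2,3,4,5-tetramethoxybenzaldehyde F9, the position being activated by one ortho and one para methoxy group. Pinnick oxidation of F9 (NaClO2, NaH2PO4, 2-methyl-2-butene, t-BuOH/H2O) would return to the route at 6.

## Further compounds

F1 | step 8 | 1-(2-hydroxy-3,4,6-trimethoxyphenyl)ethanone | CC(=O)c1c(O)c(OC)c(OC)cc1OC
F2 | step 8 | 2-acetyl-3,5,6-trimethoxyphenyl 2,3,4,5-tetramethoxybenzoate | CC(=O)c1c(OC(=O)c2cc(OC)c(OC)c(OC)c2OC)c(OC)c(OC)cc1OC
F3 | step 8 | 1-(2-hydroxy-3,4,6-trimethoxyphenyl)-3-(2,3,4,5-tetramethoxyphenyl)propane-1,3-dione | COc1cc(OC)c(C(=O)CC(=O)c2cc(OC)c(OC)c(OC)c2OC)c(O)c1OC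
F4 | step 4 | (E)-5-methoxy-1-(2,3,4,5-tetramethoxyphenyl)pent-4-ene-1,3-dione | CO/C=C/C(=O)CC(=O)c1cc(OC)c(OC)c(OC)c1OC
F5 | step 4 | 2-(2,3,4,5-tetramethoxyphenyl)-4H-pyran-4-one | O=c1ccoc(-c2cc(OC)c(OC)c(OC)c2OC)c1
F6 | step 7 | methyl 4-methoxy-3-(trimethylsilyloxy)but-2-enoate (E/Z mixture) | COCC(O[Si](C)(C)C)=CC(=O)OC
F7 | step 7 | 1,4-dimethoxy-1,3-bis(trimethylsilyloxy)buta-1,3-diene (mixture of geometric isomers) | COC=C(O[Si](C)(C)C)C=C(OC)O[Si](C)(C)C
F8 | step 7 | 5,7-dihydroxy-8-methoxy-2-(2,3,4,5-tetramethoxyphenyl)-4H-chromen-4-one | COc1c(O)cc(O)c2c(=O)cc(-c3cc(OC)c(OC)c(OC)c3OC)oc12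
F9 | step 2 | 2,3,4,5-tetramethoxybenzaldehyde | COc1cc(C=O)c(OC)c(OC)c1OC
A1 | alternative 1 | methyl (E)-9-(2,3,4,5-tetramethoxyphenyl)-3,5,7-trioxonon-8-enoate | COC(=O)CC(=O)CC(=O)CC(=O)/C=C/c1cc(OC)c(OC)c(OC)c1OC
A2 | alternative 1 | (E)-2',4',6'-trihydroxy-2,3,4,5-tetramethoxychalcone | O=C(/C=C/c1cc(OC)c(OC)c(OC)c1OC)c1c(O)cc(O)cc1O
A3 | alternative 1 | 5,7-dihydroxy-2-(2,3,4,5-tetramethoxyphenyl)-4H-chromen-4-one | COc1cc(-c2cc(=O)c3c(O)cc(O)cc3o2)c(OC)c(OC)c1OC
A4 | alternative 2 | 4,6,7-trimethoxy-2-(2,3,4,5-tetramethoxyphenyl)benzofuran-3(2H)-one (racemic) | COc1cc(OC)c2c(c1OC)OC(c1cc(OC)c(OC)c(OC)c1OC)C2=O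
A5 | alternative 2 | 4,6,7-trimethoxy-2-(2,3,4,5-tetramethoxyphenyl)-3-(trimethylsilyloxy)benzofuran | COc1cc(OC)c2c(O[Si](C)(C)C)c(-c3cc(OC)c(OC)c(OC)c3OC)oc2c1OC
A6 | alternative 2 | 3-chloro-5,7,8-trimethoxy-2-(2,3,4,5-tetramethoxyphenyl)-4H-chromen-4-one | COc1cc(OC)c2c(=O)c(Cl)c(-c3cc(OC)c(OC)c(OC)c3OC)oc2c1OC
A7 | alternative 3 | 3,5-dimethoxy-2-(trimethylsilyl)phenyl trifluoromethanesulfonate | COc1cc(OC)c([Si](C)(C)C)c(OS(=O)(=O)C(F)(F)F)c1
A8 | alternative 3 | 3,5-dimethoxybenzyne (1,2-didehydro-3,5-dimethoxybenzene) | COC1=CC(OC)=CC#C1
A9 | alternative 3 | 3-(2,3,4,5-tetramethoxyphenyl)propiolic acid | COc1cc(C#CC(=O)O)c(OC)c(OC)c1OC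
A10 | alternative 3 | 5,7-dimethoxy-2-(2,3,4,5-tetramethoxyphenyl)-4H-chromen-4-one | COc1cc(OC)c2c(=O)cc(-c3cc(OC)c(OC)c(OC)c3OC)oc2c1
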